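The plan opens the pyrrole ring of the indole at its C2=C3 double bond. Apart from each other, C2 is bound only to N1 and hydrogen, and C3 only to C3a and (before the last step) hydrogen. Both atoms can therefore be traced back to CH=O groups: an N-formyl group at N1 and a formyl group at C3a. Precursor 8 is thus a benzene ring carrying ortho NHCHO and CHO groups plus the two bromines destined for C4 and C6. Low-valent titanium joins the two electrophilic carbons, strips both oxygens and closes the aromatic five-membered ring in one operation, giving 4,6-dibromoindole 10. Electrophilic bromination at C3 then finishes the target.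

Key step: step 5

Remark on the chemistry: the target has no stereocentre, axis or plane of chirality. It is achiral, so there is no enantiomer to select and no step has to control configuration.

Design of 8: the formamide N–H is left free, because secondary oxo-amides are the established substrates of this cyclisation and a protecting group would cost two steps. The C3 bromine is withheld until the end, so the reductive step meets only the two aryl C–Br bonds. Compounds 1 (also sold as 1,5-dibromo-2-methyl-3-nitrobenzene), 2 and 6 are catalogue chemicals.

Step 1
Reactants: 1 2,4-dibromo-6-nitrotoluene; 2 N,N-dimethylformamide dimethyl acetal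
Product: 3 (E)-2-(2,4-dibromo-6-nitrophenyl)-N,N-dimethylethen-1-amine
Conditions: 2 (3 equiv), DMF, 115 °C, N2, overnight; concentrate, use crude
Reagents that add atoms: N,N-dimethylformamide dimethyl acetal 2, COC(OC)N(C)C
Why: This is the first stage of the Leimgruber–Batcho sequence (condensation of an acidic benzylic methyl group with an amide acetal), in which the ortho nitro group and the two bromines acidify the CH3 enough for released methoxide to deprotonate it, the carbanion adds to the formamidinium ion and loss of methanol gives the push–pull (E)-enamine, while both bromines lie meta to the nitro group and are not activated for SNAr.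

Step 2
Reactants: 3 (E)-2-(2,4-dibromo-6-nitrophenyl)-N,N-dimethylethen-1-amine
Product: 4 2,4-dibromo-6-nitrobenzaldehyde
Conditions: NaIO4 (3 equiv), THF/H2O, 0 °C → rt
Reagents that add atoms: sodium periodate, [Na+].[O-]I(=O)(=O)=O
Why: Periodate oxidative cleavage of the electron-rich enamine C=C bond is the standard conversion of such enamines into 2-nitrobenzaldehydes, should stop at the aldehyde, and leaves the nitro group and the aryl bromides untouched.

Step 3
Reactants: 4 2,4-dibromo-6-nitrobenzaldehyde
Product: 5 2-amino-4,6-dibromobenzaldehyde
Conditions: Fe powder (5 equiv), AcOH/EtOH/H2O, 65 °C
Reagents that add atoms: none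
Why: In this Béchamp-type reduction, iron in weak acid takes the nitro group via nitroso and hydroxylamine to the amine without touching the aldehyde or the C–Br bonds (which catalytic hydrogenation would endanger), and the product, a vinylogous amide with an internal N–H···O=C hydrogen bond and two withdrawing bromines, should resist self-condensation.

Step 4
Reactants: 5 2-amino-4,6-dibromobenzaldehyde; 6 formic acid
Product: 8 N-(3,5-dibromo-2-formylphenyl)formamide, via acetic formic anhydride 7 (not isolated)
Conditions: 6, Ac2O, 55 °C, 2 h, then 0 °C; add to 5, THF, 0 °C → rt
Reagents that add atoms: formic acid 6, OC=O (formyl group of 7 and 8); acetic anhydride, CC(=O)OC(C)=O (acetyl group of the transient 7 only, nothing of it remains in 8)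
Why: In this N-formylation with a mixed anhydride (nucleophilic acyl substitution), the weakly nucleophilic aniline attacks the less hindered and more electrophilic formyl carbon of 7, so formyl rather than acetyl should be transferred at or below room temperature, where the aldehyde is inert.

Step 5
Reactants: 8 N-(3,5-dibromo-2-formylphenyl)formamide
Product: 10 4,6-dibromo-1H-indole, via titanium indoline-2,3-diolate 9 (not isolated)
Conditions: TiCl3 (5 equiv), Zn dust (10 equiv), DME, reflux, 2 h, Ar; then 8 in DME by syringe pump over 8 h (final ca. 0.01 M), reflux
Reagents that add atoms: titanium(III) chloride, Cl[Ti](Cl)Cl (titanium and chloride enter only the transient 9; no reagent atom remains in 10)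
Why: Low-valent titanium binds both carbonyl oxygens of 8 and reduces the aryl aldehyde, the more easily reduced partner, to a metal-bound ketyl (after a second electron, a titanaoxirane-like carbanion equivalent) whose carbon, the future C3, adds to the formamide carbon, the future C2, to give the chelated diolate 9. Scission of both C–O bonds on the oxophilic metal, eased at C2 by the N1 lone pair and pulled forward by the aromaticity of the emerging pyrrole ring, should then release 10. The closest known reaction type is the titanium-induced reductive cyclisation of 2-acylamino aryl carbonyl compounds (Fürstner indole synthesis, an intramolecular McMurry-type oxo-amide coupling), of which the CHO/NHCHO pair is the least substituted member. The one ring formed, the five-membered pyrrole ring, closes in a 5-exo-trig mode, since C3 attacks a C2=O bond whose oxygen stays outside the ring; the two sp3 carbons of 9 are flattened again, so no stereocentre is created in 10. Ring closure has to beat pinacol or stilbene dimerisation of the aldehyde, which the ortho placement of the two groups on C3a and C7a (both oxygens can sit on one titanium centre) and the low stationary concentration from syringe-pump addition should secure. The C–Br bonds, ortho and para to the ketyl carbon, must also survive, which is credible because 2- and 4-bromobenzaldehydes and bromobenzophenones are standard substrates of Ti/Zn carbonyl couplings.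

Step 6
Reactants: 10 4,6-dibromo-1H-indole
Product: 11 3,4,6-tribromo-1H-indole
Conditions: NBS (1.0 equiv), dry DMF, 0 °C, dark
Reagents that add atoms: N-bromosuccinimide, O=C1CCC(=O)N1Br
Why: In this electrophilic aromatic substitution of an indole, C3 is the β-carbon of the N1–C2=C3 enamine and by far the most nucleophilic position, the benzene ring is deactivated by its two bromines, and one equivalent of NBS at low temperature should stop after monobromination despite the peri bromine at C4.

Compound list
1 | 2,4-dibromo-6-nitrotoluene (1,5-dibromo-2-methyl-3-nitrobenzene) | Cc1c(Br)cc(Br)cc1[N+](=O)[O-] | starting material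
2 | N,N-dimethylformamide dimethyl acetal | COC(OC)N(C)C | starting material
3 | (E)-2-(2,4-dibromo-6-nitrophenyl)-N,N-dimethylethen-1-amine | CN(C)/C=C/c1c(Br)cc(Br)cc1[N+](=O)[O-] | intermediate
4 | 2,4-dibromo-6-nitrobenzaldehyde | O=Cc1c(Br)cc(Br)cc1[N+](=O)[O-] | intermediate
5 | 2-amino-4,6-dibromobenzaldehyde | Nc1cc(Br)cc(Br)c1C=O | intermediate
6 | formic acid | OC=O | starting material
7 | acetic formic anhydride (made in the flask, not isolated) | CC(=O)OC=O | intermediate
8 | N-(3,5-dibromo-2-formylphenyl)formamide | O=CNc1cc(Br)cc(Br)c1C=O | intermediate
9 | titanium(IV) chelate of cis-4,6-dibromoindoline-2,3-diol, drawn in its simplest form with a TiCl2 unit (not isolated; racemic, relative configuration shown, both sp3 centres vanish in the same step) | Cl[Ti]1(Cl)O[C@H]2Nc3cc(Br)cc(Br)c3[C@H]2O1 | intermediate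
10 | 4,6-dibromo-1H-indole | Brc1cc(Br)c2cc[nH]c2c1 | intermediate
11 | 3,4,6-tribromo-1H-indole (achiral) | Brc1cc(Br)c2c(Br)c[nH]c2c1 | target

Total step count: 6. Longest linear sequence: 6 steps (1 → 3 → 4 → 5 → 8 → 10 → 11).

Steps most likely to fail

Step 5. Intermolecular pinacol or olefin coupling of the aldehyde may outrun ring closure. Electron transfer into the ketyl-conjugated ring may cause reductive loss of bromine. The aldehyde may simply be reduced, or the formamide cleaved by the Lewis-acidic salts. The fallback sets out from enamine 3 and comes back at 10, and it forms the N1–C2 bond instead of the C2–C3 bond. This is the second stage of the Leimgruber–Batcho indole synthesis. Iron powder in acetic acid at about 80 °C reduces the nitro group of 3 to give (E)-3,5-dibromo-2-[2-(dimethylamino)ethenyl]aniline F1. The amino group of F1 adds to the protonated enamine carbon, and loss of dimethylamine aromatises the ring to 10.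

Step 6. A second bromination at C2 may occur, traces of water may cause oxidation towards the oxindole, and the free N–H 3-bromoindole may suffer acid- or light-induced bromine migration and decomposition during isolation. The fallback sets out from 10 and comes back at 11, and it brominates a silyl-protected indole, which is easier to handle. NaH and TIPSCl in THF at 0 °C should give 4,6-dibromo-1-(triisopropylsilyl)-1H-indole F2, whose bulky silyl group shields C2. NBS in THF at −78 °C should then give 3,4,6-tribromo-1-(triisopropylsilyl)-1H-indole F3, which can be purified without special care. TBAF in THF at 0 °C releases 11 under non-acidic conditions just before use.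

Step 3. The neighbouring aldehyde may capture the hydroxylamine stage (closure to an anthranil), and the amino aldehyde may self-condense under acid during reduction and work-up. The fallback sets out from 4 and comes back at 8, and it never lets a free amine and a free aldehyde coexist. Ethylene glycol with catalytic p-TsOH in toluene (Dean–Stark) should give 2-(2,4-dibromo-6-nitrophenyl)-1,3-dioxolane F4. Fe/NH4Cl in EtOH/H2O should reduce F4 under near-neutral conditions to 3,5-dibromo-2-(1,3-dioxolan-2-yl)aniline F5. Acetic formic anhydride in THF should then give N-[3,5-dibromo-2-(1,3-dioxolan-2-yl)phenyl]formamide F6. Dilute HCl in THF/H2O at room temperature unmasks the aldehyde to give 8.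

Further compounds
F1 | step 5 | (E)-3,5-dibromo-2-[2-(dimethylamino)ethenyl]aniline | CN(C)/C=C/c1c(Br)cc(Br)cc1N
F2 | step 6 | 4,6-dibromo-1-(triisopropylsilyl)-1H-indole | CC(C)[Si](C(C)C)(C(C)C)n1ccc2c(Br)cc(Br)cc21
F3 | step 6 | 3,4,6-tribromo-1-(triisopropylsilyl)-1H-indole | CC(C)[Si](C(C)C)(C(C)C)n1cc(Br)c2c(Br)cc(Br)cc21
F4 | step 3 | 2-(2,4-dibromo-6-nitrophenyl)-1,3-dioxolane | O=[N+]([O-])c1cc(Br)cc(Br)c1C1OCCO1
F5 | step 3 | 3,5-dibromo-2-(1,3-dioxolan-2-yl)aniline | Nc1cc(Br)cc(Br)c1C1OCCO1
F6 | step 3 | N-[3,5-dibromo-2-(1,3-dioxolan-2-yl)phenyl]formamide | O=CNc1cc(Br)cc(Br)c1C1OCCO1
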